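## Retrosynthetic overview

1. The target comes from a 2α-hydroxy-germacra-1(10)E,4Z-dienolide by one hydroxyl-directed double epoxidation; the angelate comes from Yamaguchi acylation of the C8 alcohol and the exocyclic methylene from Eschenmoser methylenation.
2. The trans-fused γ-lactone comes from a C6 ketone carrying an acetate arm on C7, by chelation-controlled reduction and lactonisation.
3. The ten-membered ring comes from an anionic oxy-Cope ([3,3]) ring expansion of a 1-alkenyl-6-isopropenylcyclohex-2-en-1-ol with in-situ enolate alkylation. This key step makes C8–C9 and sets C8, C7 and the 1(10)E olefin; the 4Z olefin is the old ring olefin.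
4. The Cope substrate comes from a trans-5-silyloxy-6-isopropenyl-3-methylcyclohex-2-enone and lithium (4-methoxybenzyloxy)acetylide, followed by LiAlH4 trans-reduction to the (E)-enol ether.
5. The cyclohexenone comes from (S)-pulegone, whose single stereocentre relays chirality to the two ring stereocentres and is then erased. Ring order: six-membered ring (bought), ten-membered ring, lactone, two oxiranes.

Assumption 1: the SMILES is taken literally, i.e. (1R,2S,4R,5S,6S,7R,8S,10R): 1β,10α-epoxide (trans), 4α,5α-epoxide (cis), 2α-OH, 8α-O-angeloyl, trans-fused 12,6α-olide.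

Assumption 2: (S)-(−)-pulegone, the less common commercial enantiomer, is accepted as the bought chiral starting material.

Numbering note: ten-membered-ring compounds are numbered as germacranes (C1–C10 around the ring, C14 on C10, C15 on C4, C11–C13 on C7; α/β as in the usual germacranolide drawing with H7 α).

This route is designed on paper and has not been run; stereochemical outcomes on the ten-membered ring rest on conformational models.

## Route

Step 1
Reactants: 1 (S)-(−)-pulegone
Product: 3 (5S)-5-methyl-2-(prop-1-en-2-yl)cyclohex-2-en-1-one, via silyl dienol ether 2 (not isolated)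
Conditions: TMSCl, NaI, Et3N, MeCN, 23 °C; then Pd(OAc)2 (1.05 equiv), MeCN, 23 °C
Reagents that add atoms: chlorotrimethylsilane, C[Si](C)(C)Cl (silyl group of 2 only, lost again on the way to 3)
Why: Soft enolisation through the γ-position gives the thermodynamic 2-silyloxy-1,3-diene, and Saegusa–Ito oxidation (palladation at C2, β-hydride elimination from C3) installs the endocyclic C2=C3 bond without touching the bought C5 stereocentre.

Step 2
Reactants: 3 (5S)-5-methyl-2-(prop-1-en-2-yl)cyclohex-2-en-1-one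
Product: 5 (2S,3S,5S)-3-hydroxy-5-methyl-2-(prop-1-en-2-yl)cyclohexan-1-one, via pinacol boronate 4 (not isolated)
Conditions: B2pin2 (1.1 equiv), CuCl (5 mol %), Xantphos (5 mol %), NaOt-Bu (10 mol %), MeOH (2 equiv), THF, 23 °C; then NaBO3·4H2O, THF/H2O, 23 °C
Reagents that add atoms: bis(pinacolato)diboron, CC1(C)OB(OC1(C)C)B1OC(C)(C)C(C)(C)O1 (boryl group of 4); sodium perborate, O=BO[O-].[Na+] (hydroxyl oxygen of 5)
Why: Copper-catalysed conjugate borylation with an achiral ligand adds boron to C3 by axial attack anti to the C5 methyl (3,5-trans), the enolate is protonated axially anti to the new C–B bond (2,3-cis, isopropenyl equatorial), and perborate oxidation replaces boron by hydroxyl with retention.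

Step 3
Reactants: 5 (2S,3S,5S)-3-hydroxy-5-methyl-2-(prop-1-en-2-yl)cyclohexan-1-one
Product: 6 (1S,3S)-5-methyl-2-(prop-1-en-2-yl)cyclohexane-1,3-diol (anti diol; new C1–OH cis to methyl and trans to isopropenyl)
Conditions: Me4NBH(OAc)3 (5 equiv), MeCN/AcOH 1:1, −30 °C
Reagents that add atoms: none
Why: Evans–Saksena directed reduction, in which the axial C3 hydroxyl binds the triacetoxyborohydride and delivers hydride intramolecularly to the same face of C1, gives the 1,3-anti diol with the new C1 hydroxyl equatorial.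

Step 4
Reactants: 6 (1S,3S)-5-methyl-2-(prop-1-en-2-yl)cyclohexane-1,3-diol
Product: 7 (1S,2S,3S,5S)-3-[(tert-butyldimethylsilyl)oxy]-5-methyl-2-(prop-1-en-2-yl)cyclohexan-1-ol
Conditions: TBSCl (1.05 equiv), imidazole, DMF, −20 → 0 °C
Reagents that add atoms: tert-butyldimethylsilyl chloride, CC(C)(C)[Si](C)(C)Cl
Why: Corey silylation distinguishes the unhindered equatorial hydroxyl from the axial one (shielded by syn-axial hydrogens), so the oxygen that becomes the C2 hydroxyl of the target is protected and no stereocentre is touched.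

Step 5
Reactants: 7 (1S,2S,3S,5S)-3-[(tert-butyldimethylsilyl)oxy]-5-methyl-2-(prop-1-en-2-yl)cyclohexan-1-ol
Product: 8 (2R,3S,5R)-3-[(tert-butyldimethylsilyl)oxy]-5-methyl-2-(prop-1-en-2-yl)cyclohexan-1-one
Conditions: Dess–Martin periodinane, NaHCO3, CH2Cl2, 0 → 23 °C
Reagents that add atoms: none
Why: Dess–Martin oxidation of the remaining axial alcohol under buffered conditions completes the exchange of oxidation level between the two oxygens, and the all-equatorial 2,3-trans ketone formed is also the thermodynamic α-epimer, so it does not scramble.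

Step 6
Reactants: 8 (2R,3S,5R)-3-[(tert-butyldimethylsilyl)oxy]-5-methyl-2-(prop-1-en-2-yl)cyclohexan-1-one
Product: 10 (5S,6R)-5-[(tert-butyldimethylsilyl)oxy]-3-methyl-6-(prop-1-en-2-yl)cyclohex-2-en-1-one, via trimethylsilyl enol ether 9 (not isolated)
Conditions: LiN(i-Pr)2 (commercial solution), TMSCl, THF, −78 °C; then Pd(OAc)2 (1.1 equiv), MeCN, 23 °C
Reagents that add atoms: chlorotrimethylsilane, C[Si](C)(C)Cl (silyl group of 9 only)
Why: Kinetic deprotonation at the unhindered CH2 (not the isopropenyl-bearing methine) followed by Saegusa–Ito oxidation gives the enone, erasing the relay methyl stereocentre and leaving the trans 5-silyloxy/6-isopropenyl pair that it controlled.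

Step 7
Reactants: 11 4-methoxybenzyl alcohol; 12 trichloroethylene
Product: 14 (E)-1,2-dichlorovinyl 4-methoxybenzyl ether, via dichloroacetylene 13 (not isolated)
Conditions: KH (2.2 equiv), THF, 0 °C; Cl2C=CHCl, 0 → 23 °C; H2O quench
Reagents that add atoms: none
Why: Greene's alkynyl-ether precursor synthesis, in which the potassium alkoxide adds to dichloroacetylene generated in situ by dehydrochlorination of trichloroethylene (net addition–elimination); no stereocentre is formed.

Step 8
Reactants: 14 (E)-1,2-dichlorovinyl 4-methoxybenzyl ether; 10 (5S,6R)-5-[(tert-butyldimethylsilyl)oxy]-3-methyl-6-(prop-1-en-2-yl)cyclohex-2-en-1-one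
Product: 17 (1R,5S,6R)-5-[(tert-butyldimethylsilyl)oxy]-1-{(E)-2-[(4-methoxybenzyl)oxy]ethenyl}-3-methyl-6-(prop-1-en-2-yl)cyclohex-2-en-1-ol, via lithium alkoxyacetylide 15 (not isolated), via lithium propargylic alkoxide 16 (not isolated)
Conditions: 14 (1.3 equiv), n-BuLi (2.6 equiv), THF, −78 → −40 °C; 10, −78 °C; then LiAlH4 (3 equiv), −78 → 23 °C; aq. potassium sodium tartrate
Reagents that add atoms: none
Why: Elimination then chlorine–lithium exchange gives the lithium alkoxyacetylide, which adds 1,2 to the enone anti to the neighbouring isopropenyl group, and LiAlH4 reduces the propargylic alkoxide by hydroxyl-directed trans-hydroalumination to the (E)-enol ether (the carbinol epimer would converge in step 9, where that stereocentre is destroyed).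

Step 9
Reactants: 17 (1R,5S,6R)-5-[(tert-butyldimethylsilyl)oxy]-1-{(E)-2-[(4-methoxybenzyl)oxy]ethenyl}-3-methyl-6-(prop-1-en-2-yl)cyclohex-2-en-1-ol; 18 methyl bromoacetate
Product: 20 methyl 2-[(2S,7R,8S)-2-(tert-butyldimethylsilyloxy)-8-(4-methoxybenzyloxy)-4,10-dimethyl-6-oxocyclodeca-1(10)E,4Z-dien-7-yl]acetate, via potassium enolate 19 (not isolated)
Conditions: KN(SiMe3)2 (1.1 equiv), 18-crown-6 (1.2 equiv), THF, −20 → 23 °C; then 18, −78 → −40 °C
Reagents that add atoms: none
Why: Anionic oxy-Cope rearrangement ([3,3]-sigmatropic) through the chair with both alkenyl groups equatorial on the cyclohexene forms the C8–C9 bond, the ten-membered ring and the (E)-C1=C10 olefin (C4=C5 stays Z), sets C8 as S by chirality transfer from C1 because the (E)-enol ether places the ether oxygen equatorial, and the regiodefined enolate is alkylated in situ on its exo face anti to C9, placing the acetate arm trans to the C8 ether (7R).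

Step 10
Reactants: 20 methyl 2-[(2S,7R,8S)-2-(tert-butyldimethylsilyloxy)-8-(4-methoxybenzyloxy)-4,10-dimethyl-6-oxocyclodeca-1(10)E,4Z-dien-7-yl]acetate
Product: 22 (2S,6R,7R,8S)-2-(tert-butyldimethylsilyloxy)-8-(4-methoxybenzyloxy)-13-norgermacra-1(10)E,4Z-dien-12,6-olide, via hydroxy ester 21 (not isolated)
Conditions: Zn(BH4)2, Et2O, −40 → 0 °C; aq. NH4Cl; then PPTS (cat.), CH2Cl2, 23 °C
Reagents that add atoms: none
Why: Chelation-controlled 1,2-reduction, in which zinc bridges the C6 carbonyl and the C8 benzylic ether and hydride attacks anti to the pseudo-axial C7 substituent, gives the 6,8-syn (6α) alcohol, which closes onto the C7 ester arm as the trans-fused γ-lactone.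

Step 11
Reactants: 22 (2S,6R,7R,8S)-2-(tert-butyldimethylsilyloxy)-8-(4-methoxybenzyloxy)-13-norgermacra-1(10)E,4Z-dien-12,6-olide
Product: 25 (2S,6R,7R,8S)-2-(tert-butyldimethylsilyloxy)-8-(4-methoxybenzyloxy)germacra-1(10)E,4Z,11(13)-trien-12,6-olide, via Mannich base 23 (not isolated), via trimethylammonium iodide 24 (not isolated)
Conditions: LiN(i-Pr)2 (commercial solution), THF, −78 °C; CH2=NMe2+ I−, −78 → 0 °C; then MeI, MeOH, 23 °C; then DBU, CH2Cl2, 23 °C
Reagents that add atoms: N,N-dimethylmethyleneiminium iodide (Eschenmoser's salt), C=[N+](C)C.[I-] (the methylene carbon); iodomethane, CI (N-methyl of 24 only)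
Why: Eschenmoser α-methylenation (Mannich reaction of the lactone enolate, N-quaternisation, base-induced elimination of trimethylamine) gives the exocyclic methylene, so C11 ends as a non-stereogenic sp2 carbon.

Step 12
Reactants: 25 (2S,6R,7R,8S)-2-(tert-butyldimethylsilyloxy)-8-(4-methoxybenzyloxy)germacra-1(10)E,4Z,11(13)-trien-12,6-olide
Product: 26 (2S,6R,7R,8S)-2-(tert-butyldimethylsilyloxy)-8-hydroxygermacra-1(10)E,4Z,11(13)-trien-12,6-olide
Conditions: DDQ, CH2Cl2/aq. NaH2PO4–Na2HPO4 (pH 7) 10:1, 0 °C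
Reagents that add atoms: none
Why: Oxidative cleavage of the 4-methoxybenzyl ether by DDQ (benzylic hydride abstraction, hydrolysis of the oxocarbenium ion) under buffered conditions leaves silyl ether, lactone and olefins intact and the C8–O bond untouched.

Step 13
Reactants: 26 (2S,6R,7R,8S)-2-(tert-butyldimethylsilyloxy)-8-hydroxygermacra-1(10)E,4Z,11(13)-trien-12,6-olide; 27 angelic acid
Product: 29 (2S,6R,7R,8S)-8-angeloyloxy-2-(tert-butyldimethylsilyloxy)germacra-1(10)E,4Z,11(13)-trien-12,6-olide, via mixed anhydride 28 (not isolated)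
Conditions: 27, 2,4,6-Cl3C6H2COCl, Et3N, PhMe, 23 °C; then 26, PhMe, 80 °C
Reagents that add atoms: 2,4,6-trichlorobenzoyl chloride, O=C(Cl)c1c(Cl)cc(Cl)cc1Cl (aroyl group of 28 only)
Why: Yamaguchi esterification through the mixed anhydride, run without a nucleophilic amine catalyst so the (Z)-2-methylbut-2-enoyl group is not isomerised to the tiglate, acylates oxygen with retention at C8.

Step 14
Reactants: 29 (2S,6R,7R,8S)-8-angeloyloxy-2-(tert-butyldimethylsilyloxy)germacra-1(10)E,4Z,11(13)-trien-12,6-olide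
Product: 30 (2S,6R,7R,8S)-8-angeloyloxy-2-hydroxygermacra-1(10)E,4Z,11(13)-trien-12,6-olide
Conditions: HF·pyridine, pyridine, THF, 0 → 23 °C
Reagents that add atoms: none
Why: Buffered fluoride desilylation frees the allylic C2 hydroxyl without acid-triggered transannular cyclisation of the 1,5-diene or conjugate addition to the methylene lactone.

Step 15
Reactants: 30 (2S,6R,7R,8S)-8-angeloyloxy-2-hydroxygermacra-1(10)E,4Z,11(13)-trien-12,6-olide
Product: 31 (1R,2S,4R,5S,6S,7R,8S,10R)-8-angeloyloxy-1,10:4,5-diepoxy-2-hydroxygermacr-11(13)-en-12,6-olide (CNP0388761.2)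
Conditions: VO(acac)2 (10 mol %), t-BuOOH (2.5 equiv, in decane), CH2Cl2, 0 → 23 °C
Reagents that add atoms: tert-butyl hydroperoxide, CC(C)(C)OO (both epoxide oxygens)
Why: Hydroxyl-directed vanadium-catalysed epoxidation, in which the 2α-hydroxyl sits on the outer face of the (E)-C1=C10 olefin with H2 eclipsing the cis methyl (allylic 1,3-strain) and so gives the threo 1β,10α-epoxide, then acts as a homoallylic director to the same (α) face of the (Z)-C4=C5 olefin to give the cis 4α,5α-epoxide, while the electron-poor methylene lactone and angelate do not react.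

## Compound list

1 | (S)-(−)-pulegone, i.e. (5S)-5-methyl-2-(propan-2-ylidene)cyclohexan-1-one | C[C@H]1CCC(=C(C)C)C(=O)C1 | starting material
2 | trimethyl{[(5S)-5-methyl-2-(prop-1-en-2-yl)cyclohex-1-en-1-yl]oxy}silane (extended silyl dienol ether) | C[C@H]1CCC(C(C)=C)=C(O[Si](C)(C)C)C1 | intermediate
3 | (5S)-5-methyl-2-(prop-1-en-2-yl)cyclohex-2-en-1-one | C[C@H]1CC=C(C(C)=C)C(=O)C1 | intermediate
4 | 5-methyl-2-(prop-1-en-2-yl)-3-(4,4,5,5-tetramethyl-1,3,2-dioxaborolan-2-yl)cyclohexan-1-one (boryl trans to methyl, cis to isopropenyl) | CC(=C)[C@H]1[C@@H](B2OC(C)(C)C(C)(C)O2)C[C@H](C)CC1=O | intermediate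
5 | (2S,3S,5S)-3-hydroxy-5-methyl-2-(prop-1-en-2-yl)cyclohexan-1-one | CC(=C)[C@H]1[C@@H](O)C[C@H](C)CC1=O | intermediate
6 | (1S,3S)-5-methyl-2-(prop-1-en-2-yl)cyclohexane-1,3-diol (anti diol; isopropenyl trans to methyl) | CC(=C)[C@H]1[C@@H](O)C[C@H](C)C[C@@H]1O | intermediate
7 | (1S,2S,3S,5S)-3-[(tert-butyldimethylsilyl)oxy]-5-methyl-2-(prop-1-en-2-yl)cyclohexan-1-ol | CC(=C)[C@H]1[C@@H](O)C[C@H](C)C[C@@H]1O[Si](C)(C)C(C)(C)C | intermediate
8 | (2R,3S,5R)-3-[(tert-butyldimethylsilyl)oxy]-5-methyl-2-(prop-1-en-2-yl)cyclohexan-1-one (all substituents equatorial) | CC(=C)[C@H]1C(=O)C[C@H](C)C[C@@H]1O[Si](C)(C)C(C)(C)C | intermediate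
9 | kinetic trimethylsilyl enol ether of 8 (enol double bond toward the CH2) | CC(=C)[C@H]1C(O[Si](C)(C)C)=C[C@H](C)C[C@@H]1O[Si](C)(C)C(C)(C)C | intermediate
10 | (5S,6R)-5-[(tert-butyldimethylsilyl)oxy]-3-methyl-6-(prop-1-en-2-yl)cyclohex-2-en-1-one | CC(=C)[C@H]1C(=O)C=C(C)C[C@@H]1O[Si](C)(C)C(C)(C)C | intermediate
11 | 4-methoxybenzyl alcohol | COc1ccc(CO)cc1 | starting material
12 | trichloroethylene | ClC=C(Cl)Cl | starting material
13 | dichloroacetylene (formed in situ) | ClC#CCl | intermediate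
14 | (E)-1,2-dichlorovinyl 4-methoxybenzyl ether | COc1ccc(CO/C(Cl)=C\Cl)cc1 | intermediate
15 | lithium [(4-methoxybenzyl)oxy]ethynide | [Li+].[C-]#COCc1ccc(OC)cc1 | intermediate
16 | lithium (1S,5S,6R)-5-[(tert-butyldimethylsilyl)oxy]-1-{[(4-methoxybenzyl)oxy]ethynyl}-3-methyl-6-(prop-1-en-2-yl)cyclohex-2-en-1-olate | [Li+].CC(=C)[C@H]1[C@]([O-])(C#COCc2ccc(OC)cc2)C=C(C)C[C@@H]1O[Si](C)(C)C(C)(C)C | intermediate
17 | (1R,5S,6R)-5-[(tert-butyldimethylsilyl)oxy]-1-{(E)-2-[(4-methoxybenzyl)oxy]ethenyl}-3-methyl-6-(prop-1-en-2-yl)cyclohex-2-en-1-ol (alkenyl trans to isopropenyl) | CC(=C)[C@H]1[C@](O)(/C=C/OCc2ccc(OC)cc2)C=C(C)C[C@@H]1O[Si](C)(C)C(C)(C)C | intermediate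
18 | methyl bromoacetate | COC(=O)CBr | starting material
19 | potassium (2S,8S)-2-(tert-butyldimethylsilyloxy)-8-(4-methoxybenzyloxy)-4,10-dimethylcyclodeca-1(10)E,4Z,6Z-trien-6-olate (germacrane numbering) | [K+].C1/C(C)=C/[C@@H](O[Si](C)(C)C(C)(C)C)C/C(C)=C\C(\[O-])=C\[C@H]1OCc2ccc(OC)cc2 | intermediate
20 | methyl 2-[(2S,7R,8S)-2-(tert-butyldimethylsilyloxy)-8-(4-methoxybenzyloxy)-4,10-dimethyl-6-oxocyclodeca-1(10)E,4Z-dien-7-yl]acetate (germacrane numbering) | C1/C(C)=C/[C@@H](O[Si](C)(C)C(C)(C)C)C/C(C)=C\C(=O)[C@H](CC(=O)OC)[C@H]1OCc2ccc(OC)cc2 | intermediate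
21 | methyl 2-[(2S,6R,7S,8S)-2-(tert-butyldimethylsilyloxy)-6-hydroxy-8-(4-methoxybenzyloxy)-4,10-dimethylcyclodeca-1(10)E,4Z-dien-7-yl]acetate (6α-OH) | C1/C(C)=C/[C@@H](O[Si](C)(C)C(C)(C)C)C/C(C)=C\[C@@H](O)[C@H](CC(=O)OC)[C@H]1OCc2ccc(OC)cc2 | intermediate
22 | (2S,6R,7R,8S)-2-(tert-butyldimethylsilyloxy)-8-(4-methoxybenzyloxy)-13-norgermacra-1(10)E,4Z-dien-12,6-olide | C1/C(C)=C/[C@@H](O[Si](C)(C)C(C)(C)C)C/C(C)=C\[C@H]2OC(=O)C[C@@H]2[C@H]1OCc3ccc(OC)cc3 | intermediate
23 | 11-[(dimethylamino)methyl] derivative of 22 (C11 not controlled, removed in the elimination) | C1/C(C)=C/[C@@H](O[Si](C)(C)C(C)(C)C)C/C(C)=C\[C@H]2OC(=O)C(CN(C)C)[C@@H]2[C@H]1OCc3ccc(OC)cc3 | intermediate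
24 | N-methyl quaternary ammonium iodide of 23 | C1/C(C)=C/[C@@H](O[Si](C)(C)C(C)(C)C)C/C(C)=C\[C@H]2OC(=O)C(C[N+](C)(C)C)[C@@H]2[C@H]1OCc3ccc(OC)cc3.[I-] | intermediate
25 | (2S,6R,7R,8S)-2-(tert-butyldimethylsilyloxy)-8-(4-methoxybenzyloxy)germacra-1(10)E,4Z,11(13)-trien-12,6-olide | C1/C(C)=C/[C@@H](O[Si](C)(C)C(C)(C)C)C/C(C)=C\[C@H]2OC(=O)C(=C)[C@@H]2[C@H]1OCc3ccc(OC)cc3 | intermediate
26 | (2S,6R,7R,8S)-2-(tert-butyldimethylsilyloxy)-8-hydroxygermacra-1(10)E,4Z,11(13)-trien-12,6-olide | C1/C(C)=C/[C@@H](O[Si](C)(C)C(C)(C)C)C/C(C)=C\[C@H]2OC(=O)C(=C)[C@@H]2[C@H]1O | intermediate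
27 | angelic acid, (Z)-2-methylbut-2-enoic acid | C/C=C(/C)C(=O)O | starting material
28 | (Z)-2-methylbut-2-enoic 2,4,6-trichlorobenzoic anhydride | C/C=C(/C)C(=O)OC(=O)c1c(Cl)cc(Cl)cc1Cl | intermediate
29 | (2S,6R,7R,8S)-8-angeloyloxy-2-(tert-butyldimethylsilyloxy)germacra-1(10)E,4Z,11(13)-trien-12,6-olide | C1/C(C)=C/[C@@H](O[Si](C)(C)C(C)(C)C)C/C(C)=C\[C@H]2OC(=O)C(=C)[C@@H]2[C@H]1OC(=O)/C(C)=C\C | intermediate
30 | (2S,6R,7R,8S)-8-angeloyloxy-2-hydroxygermacra-1(10)E,4Z,11(13)-trien-12,6-olide | C1/C(C)=C/[C@@H](O)C/C(C)=C\[C@H]2OC(=O)C(=C)[C@@H]2[C@H]1OC(=O)/C(C)=C\C | intermediate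
31 | (1R,2S,4R,5S,6S,7R,8S,10R)-8-angeloyloxy-1,10:4,5-diepoxy-2-hydroxygermacr-11(13)-en-12,6-olide (CNP0388761.2) | C=C1C(=O)O[C@H]2[C@H]1[C@@H](OC(=O)/C(C)=C\C)C[C@@]1(C)O[C@@H]1[C@@H](O)C[C@@]1(C)O[C@@H]21 | target

## Step count and risks

Total step count: 15. Longest linear sequence: 14 steps (steps 1–6 and 8–15); step 7 is a one-step side branch.

The three steps most likely to fail are step 9, step 10 and step 15.

**Step 9.** The potassium enolate carries a β-ether and can expel 4-methoxybenzyl oxide while the rearrangement is running. It can also O-alkylate, and its C7 facial selectivity rests on a conformational argument (exo attack on the chair-derived conformer). The fallback sets out from 17 and returns at 20. The rearrangement is run cold (−20 → 0 °C) and the enolate is quenched at −78 °C with TMSCl, giving the trimethylsilyl enol ether F1, which is isolated. F1 is then cleaved with MeLi (THF, −78 °C) to the regiodefined lithium enolate, which is alkylated with 18 in THF/DMPU at −78 °C to give 20. This separates ring expansion from C–C bond formation and replaces the naked potassium enolate by a tighter lithium enolate at low temperature. It also lets the C7 ratio be measured and, if needed, corrected by base equilibration of 20.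

**Step 10.** Chelation through a ten-membered-ring β-ether may be weak, in which case ring conformation would decide the C6 configuration and could give the 6-epi alcohol. The fallback sets out from 20 and returns at 22. Non-chelating reduction (NaBH4, CeCl3, MeOH, −78 °C) is used, and the 6β-alcohol lactonises to the cis-fused lactone F2. LiOH (THF/H2O) opens F2 to the 6β-hydroxy acid F3. Mitsunobu lactonisation of F3 (PPh3, DIAD, PhMe, high dilution) closes the ring with inversion at C6 to give the trans-fused lactone 22.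

**Step 15.** The allylic epoxidation is well supported, but the homoallylic delivery to the (Z)-C4=C5 olefin is slower and its face selectivity on this ring is the least certain point of the route. The diepoxide is also acid-sensitive.

## Further compounds

F1 | step 9 | trimethylsilyl enol ether of the ring-expanded ketone, (2S,8S)-2-(tert-butyldimethylsilyloxy)-8-(4-methoxybenzyloxy)-4,10-dimethyl-6-(trimethylsilyloxy)cyclodeca-1(10)E,4Z,6Z-triene | C1/C(C)=C/[C@@H](O[Si](C)(C)C(C)(C)C)C/C(C)=C\C(\O[Si](C)(C)C)=C\[C@H]1OCc2ccc(OC)cc2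
F2 | step 10 | 6-epi-22, the cis-fused (2S,6S,7R,8S)-lactone | C1/C(C)=C/[C@@H](O[Si](C)(C)C(C)(C)C)C/C(C)=C\[C@@H]2OC(=O)C[C@@H]2[C@H]1OCc3ccc(OC)cc3
F3 | step 10 | 2-[(2S,6S,7S,8S)-2-(tert-butyldimethylsilyloxy)-6-hydroxy-8-(4-methoxybenzyloxy)-4,10-dimethylcyclodeca-1(10)E,4Z-dien-7-yl]acetic acid (6β-OH) | C1/C(C)=C/[C@@H](O[Si](C)(C)C(C)(C)C)C/C(C)=C\[C@H](O)[C@H](CC(=O)O)[C@H]1OCc2ccc(OC)cc2
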